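All runs are simulated for an exercise, and the scatter is random.

Cedar is the flask to think through: its activator arrives over 25 min, so starting material sits unprotected while homo dimer forms.

| flask | starting material | activator | protic impurity | temperature | remark | time |
|---|---|---|---|---|---|---|
| winter | 0.13 M | 0.156 M | 0.13 M | 105 °C | run made earlier |  |
| summer | 0.13 M | 0.078 M | 0.13 M | 116 °C | run made earlier |  |
| dusk | 0.13 M | 0.12 M | 0.13 M | 105 °C | run made earlier |  |
| autumn | 0.13 M | 0.156 M | 0.065 M | 116 °C | run made earlier |  |
| elm | 0.13 M (fed, over 25 min) | 0.156 M | 0.130 M |  | the addition at 80 °C, then warmed to 110 °C; the feed brings no volume worth counting | 2.0 h |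
| maple | 0.13 M (fed, over 25 min) | 0.156 M | 0.130 M | 110 °C | all else is in the flask from the start; the feed brings no volume worth counting | 2.0 h |
| alder | 0.13 M | 0.156 M | 0.130 M | 110 °C | everything together at the start | 2.0 h |
| cedar | 0.13 M | 0.156 M (fed, over 25 min) | 0.130 M | 110 °C | all else is in the flask from the start; the feed brings no volume worth counting | 2.0 h |

- winter (time / min: homo dimer / %, ring / %): 6.00: 2.7, 0; 8.00: 3.2, 0; 12.0: 4.5, 0.9; 20.0: 6.7, 1.2; 30.0: 7.2, 3.1; 50.0: 9.0, 5.7; 80.0: 9.3, 9.9
- summer (time / min: homo dimer / %, ring / %): 15.0: 12.2, 2.0; 30.0: 17.6, 4.6; 50.0: 19.2, 7.7; 60.0: 20.8, 8.5; 80.0: 20.8, 10.9; 90.0: 21.4, 11.2; 120: 21.1, 13.5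
- dusk (time / min: homo dimer / %, ring / %): 10.0: 4.7, 0.6; 15.0: 5.6, 1.4; 20.0: 7.3, 1.8; 30.0: 8.1, 2.4; 50.0: 10.2, 4.7; 80.0: 11.4, 7.4; 120: 12.9, 12.2
- autumn (time / min: homo dimer / %, ring / %): 10.0: 7.9, 1.9; 20.0: 12.1, 4.6; 30.0: 13.8, 8.2; 60.0: 14.9, 16.6; 120: 14.9, 24.2

(each reading ± 0.5 percentage points)

- which flask leads in amount of homo dimer, in percent of the starting material charged ("all alike" within 1.5 percentage points) (elm / maple / alder / cedar / all alike)
- how much homo dimer is there at the end, in percent of the starting material charged: elm
- how much homo dimer is there at the end, in percent of the starting material charged: maple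
- how much homo dimer is there at the end, in percent of the starting material charged: alder
- how much homo dimer is there at the end, in percent of the starting material charged: cedar

- percent here means starting material units held: one homo dimer counts as two

In a batch run, take the activator's clearing of starting material as pseudo-first-order. Homo dimer then rises at its early pace for a free window w, the plateau divided by that pace. You can read this from two runs with the same activator charge:

w(winter) = 20.7 min, w(autumn) = 18.9 min

Since 110 °C lies near the middle of 105 °C and 116 °C, I take the geometric means for alder, though autumn held less protic impurity: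

w = 19.7 min, plateau = 11.8%

If w goes inversely with [activator], winter predicts 12.1% for dusk, which reads 12.9%. But autumn predicts 29.8% for summer, which reads 21.1%, so the rule overshoots at large homo dimer shares.

During a feed, activator grows along a straight line, so cumulative clearing grows with time squared. The window lengthens to the geometric mean of w and 2t_f, which gives the stretch number, the factor by which feeding activator lengthens the free window:

S = √(2t_f/w) = 1.59

Cedar: plateau × S = 18.7%

This stretched window, 31.4 min, outlasts the feed, but activator stops rising when the feed ends, so the time-squared law overcounts the clearing after that point. Reckoned with activator level after the feed, the window is w + t_f/2 = 32.2 min, and the cedar figure becomes 19.3%.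

The forecast gave elm 7.5%, maple 9%, alder 12% and cedar 23%, reasoning that “Feeding activator leaves starting material high and unprotected”.

The flasks give elm 10.3%, maple 9.19%, alder 11.4% and cedar 16.9%, so cedar leads.

    starting material + activator → activated form (k = 0.180 M⁻¹ min⁻¹, Ea = 61.0 kJ mol⁻¹)
    activated form → ring (k = 0.00820 min⁻¹, Ea = 111 kJ mol⁻¹)
    starting material + activated form → open dimer (k = 0.190 M⁻¹ min⁻¹, Ea = 80.0 kJ mol⁻¹)
    starting material + protic impurity → quenched substrate (k = 0.0350 M⁻¹ min⁻¹, Ea = 76.0 kJ mol⁻¹)
    activated form → side product (k = 0.00580 min⁻¹, Ea = 122 kJ mol⁻¹)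
    2 starting material → homo dimer (k = 0.0320 M⁻¹ min⁻¹, Ea = 103 kJ mol⁻¹)
    (constants at 110 °C)

Cedar's ratio to alder is 1.48, below S. In cedar, half of the activation turnover was done by 0.491 h, later than the feed's end. For cedar's neighbour with 0.62 M of activator, w becomes 4.97 min and S becomes 3.17, so the stretched window is 15.8 min, shorter than the feed. The reckoning gives 9.40% of homo dimer, and that neighbour holds 9.25%.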